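**Plan**

- Ring numbering used below: C1 (C=O), C2=C3, C4 (OMe), C5 (CH2), C6 (quaternary). Retrosynthesis cuts, in order: the C6–allyl bond together with a carboxyl group on C6 (decarboxylative allylation), that carboxyl being the carbonyl of a γ-lactone closed onto the side-chain oxygen (ring A); then the cyclohexenone (ring B) at C5–C6 and C2=C3, into a 2-acetyl lactone and 2-methoxyacrolein; then the acetyl C–C bond; last the lactone back to a syn homoallylic alcohol from veratraldehyde and a Z-crotyl unit.
- Forward order: side chain with its two stereocentres, then ring A (temporary), then the acetyl group, then ring B built spiro onto ring A; finally ring A is opened, its carbonyl leaves as CO2 and the allyl group takes its place.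
- Enabling feature: in ring B, C1 and C3 are 1,5-related through C6–C5–C4, C6 is the α-carbon of the C1 ketone and C2=C3 is an enone, so the ring is the product of a conjugate addition (C6 to C5) followed by an aldol condensation (C2 to C3). C4 sits α to the latent C3 aldehyde and stays epimerisable until the ring closes. The side-chain oxygen is four atoms from C6, so a γ-lactone carbonyl standing in for the allyl CH2 makes C6 a doubly activated donor, shields one face and protects the hydroxyl group.
- Stereochemistry: the carbinol and methyl-bearing carbons come from a Z-crotylboration (reagent control). C6 is first set by the lactone face and relays its configuration to C4 in the dynamic ring closure. C6 is then erased on decarboxylation and reset by allylation trans to the C4 methoxy group, reinforced by A1,3 strain in the side chain.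

Key step: step 6

Assumption: the Z-crotylborane made from (−)-Ipc2BOMe (from (+)-α-pinene) is taken to attack the same aldehyde face as the parent allylborane, which gives the (1S,2R) alcohol; if the opposite sense were found, the antipodal borane would be used.

**Route**

Step 1
Reactants: 1 3,4-dimethoxybenzaldehyde (veratraldehyde); 2 cis-2-butene; 3 (−)-B-methoxydiisopinocampheylborane
Product: 7 (1S,2R)-1-(3,4-dimethoxyphenyl)-2-methylbut-3-en-1-ol, via (Z)-crotylpotassium 4 (not isolated), via (Z)-crotyldiisopinocampheylborane 5 (not isolated), via borinate ester 6 (not isolated)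
Conditions: KOt-Bu, n-BuLi, THF, −78 to −45 °C; 3, −78 °C; BF3·OEt2, −78 °C; 1, −78 °C; then 3 M NaOH, 30% H2O2, 23 °C
Reagents that add atoms: none
Why: Brown crotylboration through a closed chair transition state: the Z geometry of the crotyl unit should give the syn relationship and the isopinocampheyl groups should select the aldehyde face, so both side-chain stereocentres are set by the reagent.

Step 2
Reactants: 7 (1S,2R)-1-(3,4-dimethoxyphenyl)-2-methylbut-3-en-1-ol
Product: 9 (1S,2R)-1-(3,4-dimethoxyphenyl)-2-methylbutane-1,4-diol, via bis(9-borabicyclononyl) adduct 8 (not isolated)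
Conditions: 9-BBN-H (2.5 equiv), THF, 0 to 23 °C; then 3 M NaOH, 30% H2O2, 0 to 23 °C
Reagents that add atoms: hydrogen peroxide, OO
Why: Anti-Markovnikov hydroboration of the terminal alkene (the first equivalent of borane is taken up by the hydroxyl group) and oxidation with retention should give the primary alcohol without touching the two stereocentres.

Step 3
Reactants: 9 (1S,2R)-1-(3,4-dimethoxyphenyl)-2-methylbutane-1,4-diol
Product: 11 (4R,5S)-5-(3,4-dimethoxyphenyl)-4-methyloxolan-2-one (cis lactone, ring A), via lactol 10 (not isolated)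
Conditions: TEMPO (10 mol %), PhI(OAc)2 (2.5 equiv), CH2Cl2, 23 °C
Reagents that add atoms: none
Why: Nitroxyl-catalysed oxidative lactonisation: the primary alcohol is oxidised first, the aldehyde is captured by the benzylic hydroxyl group as the five-membered lactol and this is oxidised to the lactone, which leaves methyl and aryl cis.

Step 4
Reactants: 11 (4R,5S)-5-(3,4-dimethoxyphenyl)-4-methyloxolan-2-one
Product: 13 (4R,5S)-3-acetyl-5-(3,4-dimethoxyphenyl)-4-methyloxolan-2-one (C3 epimers and enol), via lithium enolate 12 (not isolated)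
Conditions: LiN(SiMe3)2 (2.2 equiv), THF, −78 °C; 1-acetylimidazole (1.2 equiv), −78 to −20 °C; aq. NH4Cl
Reagents that add atoms: 1-acetylimidazole, CC(=O)n1ccnc1
Why: Claisen-type C-acylation of the lactone enolate by an acyl imidazole, driven by deprotonation of the product by the second equivalent of base; the new C3 centre is epimerisable and becomes planar in the next step, so its configuration is of no consequence.

Step 5
Reactants: 14 1,1,2-trimethoxyethane
Product: 16 2-methoxyprop-2-enal (2-methoxyacrolein), via methoxyacetaldehyde 15 (not isolated)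
Conditions: Amberlyst-15 (H+ form), H2O, 50 °C, filter; then 37% aq. CH2O, pyrrolidine (10 mol %), EtCO2H (10 mol %), i-PrOH, 45 °C; distil
Reagents that add atoms: formaldehyde, C=O; water, O
Why: Acid-catalysed acetal hydrolysis followed by amine-catalysed α-methylenation of the aldehyde with formaldehyde (Mannich condensation and elimination), which has only one α-carbon at which to react.

Step 6
Reactants: 13 (4R,5S)-3-acetyl-5-(3,4-dimethoxyphenyl)-4-methyloxolan-2-one; 16 2-methoxyprop-2-enal
Product: 18 (3S,4R,5R,9S)-3-(3,4-dimethoxyphenyl)-9-methoxy-4-methyl-2-oxaspiro[4.5]dec-7-ene-1,6-dione, via keto aldehyde 17 (not isolated)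
Conditions: pyrrolidine (30 mol %), PhCO2H (30 mol %), toluene, 23 °C, then 60 °C
Reagents that add atoms: none
Why: Pyrrolidinium benzoate converts 16 into its iminium ion, the enol of 13 adds through its doubly activated carbon (the future C6) to the terminal CH2 of the acrolein (the future C5), and the acetyl CH3 then condenses with the liberated aldehyde and loses water, so that the C5–C6 single bond and the C2=C3 double bond of ring B arise in one flask. The closest known reaction type is the amine-mediated Robinson-type conjugate addition/aldol condensation of 2-substituted acetoacetates and 2-acetylbutyrolactone with acroleins. Ring B closes as a 6-(enolendo)-exo-trig aldol condensation in which only the acetyl CH3 can be the donor, because the other α-position is quaternary, and only the aldehyde can be the acceptor. The spiro carbon is set in the conjugate addition, which should occur on the lactone face opposite to the cis-disposed methyl and aryl groups. The methoxy-bearing carbon is set dynamically: the α-methoxy aldehyde 17 should epimerise through its enamine faster than it cyclises, and the faster closure should be the chair-like one that has the lactone carbonyl branch of the spiro carbon axial (as alkoxycarbonyl groups are in 2-alkyl-2-alkoxycarbonylcyclohexanones), the methyl-bearing branch equatorial and the methoxy group equatorial and antiperiplanar to the forming bond, which places OMe cis to the side-chain carbon as in the target. The step needs 1,4- over 1,2-addition, secured by the soft donor and iminium activation, and it needs the selection between the two interconverting aldehyde epimers, which rests on the conformational bias just described.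

Step 7
Reactants: 18 (3S,4R,5R,9S)-3-(3,4-dimethoxyphenyl)-9-methoxy-4-methyl-2-oxaspiro[4.5]dec-7-ene-1,6-dione
Product: 21 (4S,6S)-6-[(1S,2R)-1-(3,4-dimethoxyphenyl)-1-hydroxypropan-2-yl]-4-methoxy-6-(prop-2-en-1-yl)cyclohex-2-en-1-one, via potassium β-keto carboxylate 19 (not isolated), via silyl ether 20 (not isolated)
Conditions: KOSiMe3 (1.1 equiv), THF, 0 to 23 °C; then allyl acetate (1.5 equiv), Pd(PPh3)4 (5 mol %), 23 to 40 °C; then 0.5 M aq. citric acid, 0 °C
Reagents that add atoms: allyl acetate, C=CCOC(C)=O
Why: Silanolate cleavage of the lactone should give an anhydrous β-keto carboxylate with the benzylic oxygen silylated, and Tsuji–Saegusa decarboxylative allylation (π-allyl complex from zerovalent palladium and allyl acetate, loss of CO2, C-allylation of the cross-conjugated enolate) installs the allyl group; the planarised C6 should be allylated trans to the C4 methoxy group and, with the side-chain C–H eclipsing the enolate C–O bond (A1,3 strain), on the face of the side-chain methyl away from the aryl carbinol carbon, both elements leading to 6S.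

**Compound list**

1 | 3,4-dimethoxybenzaldehyde | O=Cc1ccc(OC)c(OC)c1 | starting material
2 | cis-2-butene | C/C=C\C | starting material
3 | (−)-B-methoxydiisopinocampheylborane | COB([C@@H]1C[C@@H]2C[C@@H](C2(C)C)[C@H]1C)[C@@H]1C[C@@H]2C[C@@H](C2(C)C)[C@H]1C | starting material
4 | (Z)-but-2-enylpotassium | C/C=C\[CH2-].[K+] | intermediate
5 | B-[(Z)-but-2-enyl]diisopinocampheylborane | C/C=C\CB([C@@H]1C[C@@H]2C[C@@H](C2(C)C)[C@H]1C)[C@@H]1C[C@@H]2C[C@@H](C2(C)C)[C@H]1C | intermediate
6 | diisopinocampheylborinate ester of 7 | C=C[C@@H](C)[C@H](OB([C@@H]1C[C@@H]2C[C@@H](C2(C)C)[C@H]1C)[C@@H]1C[C@@H]2C[C@@H](C2(C)C)[C@H]1C)c1ccc(OC)c(OC)c1 | intermediate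
7 | (1S,2R)-1-(3,4-dimethoxyphenyl)-2-methylbut-3-en-1-ol | C=C[C@@H](C)[C@H](O)c1ccc(OC)c(OC)c1 | intermediate
8 | O,C-bis(9-borabicyclo[3.3.1]nonan-9-yl) adduct of 7 | C(CB1C2CCCC1CCC2)[C@@H](C)[C@H](OB1C2CCCC1CCC2)c1ccc(OC)c(OC)c1 | intermediate
9 | (1S,2R)-1-(3,4-dimethoxyphenyl)-2-methylbutane-1,4-diol | OCC[C@@H](C)[C@H](O)c1ccc(OC)c(OC)c1 | intermediate
10 | (4R,5S)-5-(3,4-dimethoxyphenyl)-4-methyloxolan-2-ol (lactol, both anomers) | OC1C[C@@H](C)[C@H](O1)c2ccc(OC)c(OC)c2 | intermediate
11 | (4R,5S)-5-(3,4-dimethoxyphenyl)-4-methyloxolan-2-one | O=C1C[C@@H](C)[C@H](O1)c2ccc(OC)c(OC)c2 | intermediate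
12 | lithium enolate of 11 | [Li+].[O-]C1=C[C@@H](C)[C@H](O1)c2ccc(OC)c(OC)c2 | intermediate
13 | (4R,5S)-3-acetyl-5-(3,4-dimethoxyphenyl)-4-methyloxolan-2-one (C3 epimers) | O=C1C(C(C)=O)[C@@H](C)[C@H](O1)c2ccc(OC)c(OC)c2 | intermediate
14 | 1,1,2-trimethoxyethane | COCC(OC)OC | starting material
15 | methoxyacetaldehyde | COCC=O | intermediate
16 | 2-methoxyprop-2-enal | C=C(OC)C=O | intermediate
17 | (3R,4R,5S)-3-acetyl-5-(3,4-dimethoxyphenyl)-3-(2-methoxy-3-oxopropyl)-4-methyloxolan-2-one (both epimers at the methoxy carbon) | O=C1[C@@](C(C)=O)([C@@H](C)[C@H](O1)c2ccc(OC)c(OC)c2)CC(OC)C=O | intermediate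
18 | (3S,4R,5R,9S)-3-(3,4-dimethoxyphenyl)-9-methoxy-4-methyl-2-oxaspiro[4.5]dec-7-ene-1,6-dione | O=C2[C@@]1([C@@H](C)[C@H](O2)c3ccc(OC)c(OC)c3)C[C@H](OC)C=CC1=O | intermediate
19 | potassium (1R,5S)-1-[(1S,2R)-1-(3,4-dimethoxyphenyl)-1-(trimethylsilyloxy)propan-2-yl]-5-methoxy-2-oxocyclohex-3-ene-1-carboxylate | [K+].[O-]C(=O)[C@@]1([C@@H](C)[C@H](O[Si](C)(C)C)c2ccc(OC)c(OC)c2)C[C@H](OC)C=CC1=O | intermediate
20 | (4S,6S)-6-[(1S,2R)-1-(3,4-dimethoxyphenyl)-1-(trimethylsilyloxy)propan-2-yl]-4-methoxy-6-(prop-2-en-1-yl)cyclohex-2-en-1-one | C=CC[C@@]1([C@@H](C)[C@H](O[Si](C)(C)C)c2ccc(OC)c(OC)c2)C[C@H](OC)C=CC1=O | intermediate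
21 | (4S,6S)-6-[(1S,2R)-1-(3,4-dimethoxyphenyl)-1-hydroxypropan-2-yl]-4-methoxy-6-(prop-2-en-1-yl)cyclohex-2-en-1-one | C=CC[C@@]1([C@@H](C)[C@H](O)c2ccc(OC)c(OC)c2)C[C@H](OC)C=CC1=O | target

**Count and risks**

Total step count: 7. Longest linear sequence: 6 steps (steps 1, 2, 3, 4, 6, 7); step 5 is a one-step side branch.

Steps most likely to fail:

1. Step 6. The conjugate addition to the captodative acrolein may be slow, the amine may deacylate the quaternary 1,3-dicarbonyl array (retro-Claisen), and above all the selection between the two interconverting aldehyde epimers at ring closure may be weak or run the other way; that bias is argued from conformation and is the least certain element of the route. Fallback: the methoxy carbon is taken from the chiral pool and never placed next to an aldehyde, and ring B is closed by metathesis. Setting out from 11, C-acylation of its lithium enolate (LiN(SiMe3)2, THF, −78 °C) with (E)-but-2-enoyl chloride should give the crotonoyl lactone (4R,5S)-3-[(E)-but-2-enoyl]-5-(3,4-dimethoxyphenyl)-4-methyloxolan-2-one F1. Separately, commercial (S)-2-vinyloxirane is opened by methanol at the allylic carbon with inversion (BF3·OEt2 cat., −20 °C) to (R)-2-methoxybut-3-en-1-ol F2, which is converted (Tf2O, 2,6-lutidine, CH2Cl2, −78 °C) into (R)-2-methoxybut-3-en-1-yl trifluoromethanesulfonate F3. The sodium enolate of F1 (NaH, THF, 0 °C) is alkylated by F3 on the face opposite to methyl and aryl to give the diene (3R,4R,5S)-3-[(E)-but-2-enoyl]-5-(3,4-dimethoxyphenyl)-3-[(2S)-2-methoxybut-3-en-1-yl]-4-methyloxolan-2-one F4. Ring-closing metathesis (second-generation Hoveyda–Grubbs catalyst, CH2Cl2, 40 °C) then closes the enone with loss of propene and comes back to the route at 18.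

2. Step 7. The silanolate may attack the ring ketone instead of the lactone (fragmentation), the enolate may be protonated before it is allylated, or the allylation may discriminate poorly between the two faces. Fallback: the two events are separated. Setting out from 18, KOSiMe3 as before gives 19, and acidification (AcOH, THF, 40 °C) desilylates and decarboxylates it to the hydroxy enone (4S)-6-[(1S,2R)-1-(3,4-dimethoxyphenyl)-1-hydroxypropan-2-yl]-4-methoxycyclohex-2-en-1-one F5 (both C6 epimers). Silylation (TBSOTf, 2,6-lutidine, CH2Cl2, 0 °C) gives the tert-butyldimethylsilyl ether of F5 F6. Kinetic deprotonation at C6 (LiN(SiMe3)2, THF/DMPU, −78 °C) and allyl bromide should give, under the same facial preferences, (4S,6S)-6-[(1S,2R)-1-(tert-butyldimethylsilyloxy)-1-(3,4-dimethoxyphenyl)propan-2-yl]-4-methoxy-6-(prop-2-en-1-yl)cyclohex-2-en-1-one F7. HF·pyridine (THF, 0 °C) then comes back to the route at 21.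

3. Step 4. O-acylation, double acylation or base-induced opening of the lactone may compete with C-acylation. Fallback: aldol addition and oxidation in place of acylation. Setting out from 11, the lithium enolate (LiN(i-Pr)2, THF, −78 °C) is added to acetaldehyde to give (4R,5S)-5-(3,4-dimethoxyphenyl)-3-(1-hydroxyethyl)-4-methyloxolan-2-one F8, and Dess–Martin periodinane (CH2Cl2, NaHCO3, 23 °C) oxidises it, coming back to the route at 13.

Further compounds
F1 | step 6 | (4R,5S)-3-[(E)-but-2-enoyl]-5-(3,4-dimethoxyphenyl)-4-methyloxolan-2-one | O=C1C(C(=O)/C=C/C)[C@@H](C)[C@H](O1)c2ccc(OC)c(OC)c2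
F2 | step 6 | (R)-2-methoxybut-3-en-1-ol | OC[C@H](OC)C=C
F3 | step 6 | (R)-2-methoxybut-3-en-1-yl trifluoromethanesulfonate | FC(F)(F)S(=O)(=O)OC[C@H](OC)C=C
F4 | step 6 | (3R,4R,5S)-3-[(E)-but-2-enoyl]-5-(3,4-dimethoxyphenyl)-3-[(2S)-2-methoxybut-3-en-1-yl]-4-methyloxolan-2-one | O=C1[C@@](C(=O)/C=C/C)([C@@H](C)[C@H](O1)c2ccc(OC)c(OC)c2)C[C@H](OC)C=C
F5 | step 7 | (4S)-6-[(1S,2R)-1-(3,4-dimethoxyphenyl)-1-hydroxypropan-2-yl]-4-methoxycyclohex-2-en-1-one (both C6 epimers) | C1([C@@H](C)[C@H](O)c2ccc(OC)c(OC)c2)C[C@H](OC)C=CC1=O
F6 | step 7 | (4S)-6-[(1S,2R)-1-(tert-butyldimethylsilyloxy)-1-(3,4-dimethoxyphenyl)propan-2-yl]-4-methoxycyclohex-2-en-1-one (both C6 epimers) | C1([C@@H](C)[C@H](O[Si](C)(C)C(C)(C)C)c2ccc(OC)c(OC)c2)C[C@H](OC)C=CC1=O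
F7 | step 7 | (4S,6S)-6-[(1S,2R)-1-(tert-butyldimethylsilyloxy)-1-(3,4-dimethoxyphenyl)propan-2-yl]-4-methoxy-6-(prop-2-en-1-yl)cyclohex-2-en-1-one | C=CC[C@@]1([C@@H](C)[C@H](O[Si](C)(C)C(C)(C)C)c2ccc(OC)c(OC)c2)C[C@H](OC)C=CC1=O
F8 | step 4 | (4R,5S)-5-(3,4-dimethoxyphenyl)-3-(1-hydroxyethyl)-4-methyloxolan-2-one | O=C1C(C(C)O)[C@@H](C)[C@H](O1)c2ccc(OC)c(OC)c2
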